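**Retrosynthetic overview**
- The lactone is the only ring formed and it is closed last: target ⇒ methyl 4-(alkyloxy)-3-hydroxy-5-methoxybenzoate + CH2O, by a proposed Mg-templated ortho-hydroxymethylative lactonisation (makes the C3–C3a bond and the lactone C–O bond).
- Aryl allyl ether C–O ⇒ methyl 3,4-dihydroxy-5-methoxybenzoate + (2E,6E)-11-acetoxy-10,11-dihydrofarnesyl bromide (acidity-controlled alkylation of the 4-OH, para to the ester).
- Side chain ⇒ (2E,6E)-farnesol, which supplies both E-alkenes; the terminal alkene is converted to the tertiary acetate by bromohydrin formation, debromination and acetylation.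

Assumption: the target has no stereogenic centre, so "single enantiomer" is taken to mean the single (2E,6E) geometric isomer.

**Route**

Step 1
Reactants: 1, (2E,6E)-farnesol
Product: 2, (2E,6E)-farnesyl tert-butyldiphenylsilyl ether
Conditions: TBDPSCl, imidazole, CH2Cl2, 0 °C → rt
Reagents that add atoms: TBDPSCl, CC(C)(C)[Si](Cl)(c1ccccc1)c1ccccc1
Why: Standard silylation of a primary allylic alcohol; the TBDPS group is stable to NBS/water, radical reduction and acylation, and the alkenes are untouched.

Step 2
Reactants: 2, (2E,6E)-farnesyl TBDPS ether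
Product: 3, (±)-(6E,10E)-3-bromo-12-[(tert-butyldiphenylsilyl)oxy]-2,6,10-trimethyldodeca-6,10-dien-2-ol (the terminal 10,11-bromohydrin in farnesol numbering)
Conditions: NBS (1.1 equiv), THF/H2O (4:1), 0 °C
Reagents that add atoms: N-bromosuccinimide, O=C1CCC(=O)N1Br; water, O
Why: van Tamelen bromohydrin formation: in aqueous THF, NBS attacks the exposed terminal alkene (the 2,3-alkene is inductively deactivated by the allylic oxygen) and water opens the bromonium ion at the tertiary carbon (Markovnikov); the C–Br stereocentre is racemic and is erased in step 3, and both E-alkenes are retained.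

Step 3
Reactants: 3, terminal bromohydrin
Product: 4, (6E,10E)-12-[(tert-butyldiphenylsilyl)oxy]-2,6,10-trimethyldodeca-6,10-dien-2-ol
Conditions: (TMS)3SiH (1.3 equiv), AIBN (cat.), toluene, 80 °C
Reagents that add atoms: none
Why: Radical-chain dehalogenation; the secondary C10 radical has only disfavoured 4-exo/5-endo cyclisation modes onto the 6,7-alkene, so it is simply reduced, leaving the tertiary alcohol, silyl ether and E-alkenes intact.

Step 4
Reactants: 4, tertiary alcohol
Product: 5, (6E,10E)-12-[(tert-butyldiphenylsilyl)oxy]-2,6,10-trimethyldodeca-6,10-dien-2-yl acetate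
Conditions: Ac2O (4 equiv), Et3N (5 equiv), DMAP (0.3 equiv), CH2Cl2, rt → 40 °C, 24 h
Reagents that add atoms: acetic anhydride, CC(=O)OC(C)=O
Why: Steglich-type DMAP-catalysed acylation via the N-acetylpyridinium ion is the standard method for hindered tertiary alcohols, and the base-only medium does not affect the silyl ether or alkenes.

Step 5
Reactants: 5, silyl ether tertiary acetate
Product: 6, (6E,10E)-12-hydroxy-2,6,10-trimethyldodeca-6,10-dien-2-yl acetate
Conditions: TBAF (1.2 equiv), AcOH (1.2 equiv), THF, 0 °C → rt
Reagents that add atoms: none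
Why: Fluoride desilylation; acetic acid buffering keeps the medium non-basic so the hindered tertiary acetate survives.

Step 6
Reactants: 6, allylic alcohol
Product: 7, (6E,10E)-12-bromo-2,6,10-trimethyldodeca-6,10-dien-2-yl acetate (used crude)
Conditions: MsCl, Et3N, THF, −40 °C; then LiBr (4 equiv), THF, 0 °C
Reagents that add atoms: lithium bromide, [Li+].[Br-] (MsCl is transient and leaves no atoms)
Why: Mesylation followed by SN2 bromide displacement at low temperature is the standard farnesyl bromide preparation; with no acid present there is no allylic transposition, E/Z leakage or ionisation of the tertiary acetate.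

Step 7
Reactants: 7, allylic bromide; 8, methyl 3,4-dihydroxy-5-methoxybenzoate (1.3 equiv)
Product: 9, methyl 4-{[(2E,6E)-11-acetoxy-3,7,11-trimethyldodeca-2,6-dien-1-yl]oxy}-3-hydroxy-5-methoxybenzoate
Conditions: Li2CO3 (1.3 equiv), DMF, 45 °C, dark
Reagents that add atoms: none
Why: Williamson ether synthesis in which the weak base deprotonates only the more acidic 4-OH (para to the ester), and its phenoxide attacks the primary allylic bromide by SN2 with retention of the 2E geometry; any 3-O-alkyl isomer has no free ortho C–H and cannot give a phthalide in step 8.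

Step 8
Reactants: 9, phenolic benzoate
Product: 10, Farnesylemefuranone F, 5-{[(2E,6E)-11-acetoxy-3,7,11-trimethyldodeca-2,6-dien-1-yl]oxy}-4-hydroxy-6-methoxyisobenzofuran-1(3H)-one
Conditions: anhydrous MgCl2 (2 equiv), Et3N (4 equiv), THF, rt, 30 min; then paraformaldehyde (1.3 equiv CH2O, portionwise), 60 °C; 1 M HCl work-up
Reagents that add atoms: paraformaldehyde (formaldehyde), C=O
Why: Proposed new method: an interrupted Casnati–Skattebøl reaction in which the magnesium phenoxide of 9 delivers CH2O through a six-membered Mg-chelated transition state to its only free ortho carbon (C2, also para to OMe), and the resulting Mg benzylic alkoxide, which normally passes hydride to a second CH2O (Oppenauer step) to give the salicylaldehyde, is instead captured by 5-exo-trig acyl substitution on the adjacent CO2Me (loss of MeOMgCl), a unimolecular step favoured by limiting formaldehyde to about one equivalent; the closest known reaction types are the MgCl2/Et3N/paraformaldehyde ortho-formylation of phenols and Lederer–Manasse hydroxymethylation, together with the spontaneous lactonisation of o-(hydroxymethyl)benzoates; the alkenes, allyl aryl ether and tertiary acetate should be inert to this weakly Lewis-acidic, basic medium.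

**Compound list**

1 | (2E,6E)-farnesol | OC/C=C(\C)CC/C=C(\C)CCC=C(C)C | starting material
2 | (2E,6E)-farnesyl tert-butyldiphenylsilyl ether | CC(C)(C)[Si](c1ccccc1)(c1ccccc1)OC/C=C(\C)CC/C=C(\C)CCC=C(C)C | intermediate
3 | (±)-(6E,10E)-3-bromo-12-[(tert-butyldiphenylsilyl)oxy]-2,6,10-trimethyldodeca-6,10-dien-2-ol | CC(C)(C)[Si](c1ccccc1)(c1ccccc1)OC/C=C(\C)CC/C=C(\C)CCC(Br)C(C)(C)O | intermediate
4 | (6E,10E)-12-[(tert-butyldiphenylsilyl)oxy]-2,6,10-trimethyldodeca-6,10-dien-2-ol | CC(C)(C)[Si](c1ccccc1)(c1ccccc1)OC/C=C(\C)CC/C=C(\C)CCCC(C)(C)O | intermediate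
5 | (6E,10E)-12-[(tert-butyldiphenylsilyl)oxy]-2,6,10-trimethyldodeca-6,10-dien-2-yl acetate | CC(C)(C)[Si](c1ccccc1)(c1ccccc1)OC/C=C(\C)CC/C=C(\C)CCCC(C)(C)OC(C)=O | intermediate
6 | (6E,10E)-12-hydroxy-2,6,10-trimethyldodeca-6,10-dien-2-yl acetate | OC/C=C(\C)CC/C=C(\C)CCCC(C)(C)OC(C)=O | intermediate
7 | (6E,10E)-12-bromo-2,6,10-trimethyldodeca-6,10-dien-2-yl acetate | BrC/C=C(\C)CC/C=C(\C)CCCC(C)(C)OC(C)=O | intermediate
8 | methyl 3,4-dihydroxy-5-methoxybenzoate (methyl 3-O-methylgallate) | COC(=O)c1cc(O)c(O)c(OC)c1 | starting material
9 | methyl 4-{[(2E,6E)-11-acetoxy-3,7,11-trimethyldodeca-2,6-dien-1-yl]oxy}-3-hydroxy-5-methoxybenzoate | COC(=O)c1cc(O)c(OC/C=C(\C)CC/C=C(\C)CCCC(C)(C)OC(C)=O)c(OC)c1 | intermediate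
10 | Farnesylemefuranone F | COc1cc2c(c(O)c1OC/C=C(\C)CC/C=C(\C)CCCC(C)(C)OC(C)=O)COC2=O | target

**Totals**
- Total step count: 8.
- Longest linear sequence: 8 steps (1 → 2 → 3 → 4 → 5 → 6 → 7 → 9 → 10); compound 8 is a purchased coupling partner.

**Three steps most likely to fail**

1. Step 8 (proposed new method). The benzylic Mg alkoxide may be oxidised to the salicylaldehyde faster than it lactonises, or hydroxymethylation may be slow at the hindered carbon between OH and CO2Me. Fallback (known chemistry, two steps): run the ordinary ortho-formylation to completion with excess paraformaldehyde (MgCl2, Et3N, MeCN, reflux) to give the methyl 2-formyl-3-hydroxybenzoate, then reduce with NaBH4 in MeOH; the o-(hydroxymethyl)benzoate lactonises to 10 on work-up.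

2. Step 2 (terminal-selective bromohydrin). Site selectivity or solubility of the lipophilic silyl ether in aqueous THF may be poor. Fallback: build the chain by C–C coupling from geraniol instead. Geranyl TBDPS ether is oxidised E-selectively at C8 (SeO2/t-BuOOH), converted to the 8-bromide, and coupled under Li2CuCl4 catalysis with the Grignard reagent from 4-bromo-2-methyl-2-(triethylsilyloxy)butane (SN2-selective, E retained). Selective TES removal then gives 4 and the route continues.

3. Step 7 (mono- and regioselective O-alkylation of the catechol). Bis-alkylation or 3-O-alkylation would waste bromide 7. Fallback: fix the regiochemistry with protecting groups on cheap material. Allylate 8 at O-4 and separate isomers, protect the 3-OH as its MOM ether, remove the allyl group with Pd(0)/morpholine, alkylate the now unique 4-OH with 7, and remove the MOM group (ZnBr2/n-PrSH) to give 9.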